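## Retrosynthetic overview

1. The 26-membered ring is closed last, at C9–C10, by an intramolecular Stille coupling of a C25 dienoate ester; that ester comes from acylating the only free hydroxyl (C25–OH) with the C1–C9 iodo-dienoic acid, and six TBS ethers are removed at the end.
2. C19–C20 is made by hydrozirconation/Negishi union of the middle fragment (C10–C19: terminal alkyne, C10 stannane) with the east fragment (C20–C36 vinyl iodide).
3. Middle fragment: C16/C17 by Brown methoxyallylboration of silylpropynal; C13, C12 and C11=C10 are then added by three consecutive boron-to-carbon 1,2-shifts (Matteson CH2 insertion, lithiation–borylation setting C12, Zweifel-type olefination with a stannyl-alkenyllithium).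
4. East fragment: anti-glycolate aldol (C24/C25), allenylstannane addition (C22/C23), cross-metathesis at C26=C27 with the side chain (methoxyallylboration, Sharpless epoxidation, allylboration). West fragment: alkoxyallylboration (C6/C7) and cross-metathesis with sorbic acid.
5. Ring order: the epoxide first (step 5), the macrocycle last (step 38).

Assumption: atom numbers follow the target (C1 lactone carbonyl, C25 the ring carbon bearing the lactone oxygen, C26–C36 the side chain, C36 its terminal CH3); TBS = tert-butyldimethylsilyl, TES = triethylsilyl, Ipc = isopinocampheyl, pin = pinacolato.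

## Side chain (C27–C36)

Step 1
Reactants: 1 butanal; 2 allyl methyl ether
Product: 4 (3S,4S)-3-methoxyhept-1-en-4-ol, via methoxyallylborane 3 (not isolated)
Conditions: 2, sBuLi, THF, −78 °C; (+)-Ipc2BOMe; BF3·OEt2; 1, −78 °C; then pH 7 buffer, H2O2, MeOH, 0 °C
Reagents that add atoms: none
Why: Brown (Z)-γ-methoxyallylboration, in which the chair transition state of the (Z)-allylborane gives the syn methoxy alcohol and the (+)-Ipc groups direct addition to the Re face of 1, setting C32 and C33.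

Step 2
Reactants: 4 (3S,4S)-3-methoxyhept-1-en-4-ol
Product: 5 (3S,4S)-4-(tert-butyldimethylsilyloxy)-3-methoxyhept-1-ene
Conditions: TBSCl, imidazole, DMF, rt
Reagents that add atoms: tert-butyldimethylsilyl chloride, CC(C)(C)[Si](C)(C)Cl
Why: Standard silyl ether formation on a secondary alcohol, which touches no stereocentre.

Step 3
Reactants: 5 (3S,4S)-4-(tert-butyldimethylsilyloxy)-3-methoxyhept-1-ene; 6 methacrolein
Product: 7 (2E,4S,5S)-5-(tert-butyldimethylsilyloxy)-4-methoxy-2-methyloct-2-enal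
Conditions: 6 (5 equiv), second-generation Hoveyda–Grubbs catalyst RuCl2(H2IMes)(=CH-C6H4-2-OiPr) (5 mol %), CH2Cl2, 40 °C
Reagents that add atoms: none
Why: Olefin cross-metathesis of a terminal alkene with excess methacrolein gives the thermodynamically favoured (E)-trisubstituted enal.

Step 4
Reactants: 7 (2E,4S,5S)-5-(tert-butyldimethylsilyloxy)-4-methoxy-2-methyloct-2-enal
Product: 8 (2E,4S,5S)-5-(tert-butyldimethylsilyloxy)-4-methoxy-2-methyloct-2-en-1-ol
Conditions: NaBH4, CeCl3·7H2O, MeOH, 0 °C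
Reagents that add atoms: none
Why: Luche reduction gives clean 1,2-reduction of the enal to the (E)-allylic alcohol.

Step 5
Reactants: 8 (2E,4S,5S)-5-(tert-butyldimethylsilyloxy)-4-methoxy-2-methyloct-2-en-1-ol
Product: 9 C29–C36 epoxy alcohol (trans-2,3-epoxy alcohol configured at C30–C33 as in the target)
Conditions: Ti(OiPr)4 (10 mol %), D-(−)-diisopropyl tartrate (12 mol %), tBuOOH, 4 Å molecular sieves, CH2Cl2, −20 °C
Reagents that add atoms: tert-butyl hydroperoxide, CC(C)(C)OO
Why: Sharpless asymmetric epoxidation of a primary (E)-allylic alcohol, where the D-(−)-tartrate ligand delivers oxygen to the face that gives the C30/C31 epoxide of the target under reagent control.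

Step 6
Reactants: 9 C29–C36 epoxy alcohol
Product: 10 C29–C36 epoxy aldehyde
Conditions: Dess–Martin periodinane, NaHCO3, CH2Cl2, 0 °C → rt
Reagents that add atoms: none
Why: Dess–Martin oxidation under buffered conditions leaves the epoxide intact, and the aldehyde has no α-hydrogen so it cannot epimerise.

Step 7
Reactants: 10 C29–C36 epoxy aldehyde
Product: 11 C27–C36 homoallylic alcohol (free C29–OH)
Conditions: (−)-Ipc2BOMe, allylMgBr, Et2O, 0 °C → rt; then 10, −78 °C; pH 7 buffer, H2O2, MeOH, 0 °C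
Reagents that add atoms: allylmagnesium bromide, C=CC[Mg]Br
Why: Brown allylboration, in which the (−)-Ipc reagent adds to the Si face of the aldehyde and sets the C29 carbinol by reagent control, overriding the bias of the epoxide.

Step 8
Reactants: 11 C27–C36 homoallylic alcohol
Product: 12 C27–C36 side-chain alkene (bis-TBS ether)
Conditions: TBSOTf, 2,6-lutidine, CH2Cl2, −78 → 0 °C
Reagents that add atoms: tert-butyldimethylsilyl triflate, CC(C)(C)[Si](C)(C)OS(=O)(=O)C(F)(F)F
Why: Silylation of the hindered secondary alcohol with the silyl triflate under non-acidic conditions that spare the epoxide.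

## East fragment (C20–C36)

Step 9
Reactants: 13 pent-3-yn-2-one
Product: 14 (R)-pent-3-yn-2-ol
Conditions: RuCl[(R,R)-TsDPEN](p-cymene) (0.5 mol %), KOH (1 mol %), iPrOH, rt
Reagents that add atoms: none
Why: Noyori asymmetric transfer hydrogenation of an alkynyl ketone, where the (R,R)-catalyst gives the (R)-propargylic alcohol.

Step 10
Reactants: 14 (R)-pent-3-yn-2-ol
Product: 15 (R)-pent-3-yn-2-yl methanesulfonate
Conditions: MsCl, Et3N, CH2Cl2, −78 °C
Reagents that add atoms: methanesulfonyl chloride, CS(=O)(=O)Cl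
Why: O-sulfonylation proceeds with retention at the carbinol carbon.

Step 11
Reactants: 15 (R)-pent-3-yn-2-yl methanesulfonate
Product: 16 (P)-tributyl(penta-2,3-dien-2-yl)stannane
Conditions: Bu3SnH, LiN(iPr)2, THF, 0 °C; CuBr·SMe2, −78 °C; then 15, −78 °C
Reagents that add atoms: tributyltin hydride, CCCC[SnH](CCCC)CCCC
Why: Anti SN2' displacement of the propargylic mesylate by the stannylcopper reagent (Marshall allenylstannane synthesis) transfers the centre chirality to the (P)-allene axis.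

Step 12
Reactants: 17 methoxyacetyl chloride
Product: 18 (R)-4-benzyl-3-(methoxyacetyl)-1,3-oxazolidine-2-thione
Conditions: (R)-4-benzyl-1,3-oxazolidine-2-thione, Et3N, CH2Cl2, 0 °C
Reagents that add atoms: (R)-4-benzyl-1,3-oxazolidine-2-thione, S=C1N[C@H](Cc2ccccc2)CO1
Why: Simple N-acylation installs the chiral auxiliary for the glycolate aldol.

Step 13
Reactants: 18 (R)-4-benzyl-3-(methoxyacetyl)-1,3-oxazolidine-2-thione; 19 (E)-crotonaldehyde
Product: 21 anti-aldol imide C23–C27 [(2S,3S,4E)-3-hydroxy-2-methoxyhex-4-enoyl imide], via titanium enolate 20 (not isolated)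
Conditions: TiCl4 (1.1 equiv), iPr2NEt (1.1 equiv), CH2Cl2, −78 °C; then 19 premixed with TiCl4 (2 equiv), −78 °C
Reagents that add atoms: none
Why: Crimmins anti-glycolate aldol, in which the benzyl group of the auxiliary shields one face of the (Z)-enolate and the TiCl4-activated aldehyde adds through an open transition state to give the 2,3-anti adduct (C24 and C25).

Step 14
Reactants: 21 anti-aldol imide C23–C27
Product: 22 TES ether of the aldol imide
Conditions: TESOTf, 2,6-lutidine, CH2Cl2, −78 °C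
Reagents that add atoms: triethylsilyl triflate, CC[Si](CC)(CC)OS(=O)(=O)C(F)(F)F
Why: The C25 hydroxyl receives the one silyl group that can later be removed selectively in the presence of TBS ethers.

Step 15
Reactants: 22 TES ether of the aldol imide
Product: 23 (2S,3S,4E)-2-methoxy-3-(triethylsilyloxy)hex-4-enal
Conditions: iBu2AlH, CH2Cl2, −78 °C; aq. KNaC4H4O6
Reagents that add atoms: none
Why: N-acyl oxazolidinethiones are reduced by iBu2AlH to a stable tetrahedral intermediate that collapses to the aldehyde on work-up, releasing the auxiliary without epimerisation.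

Step 16
Reactants: 23 (2S,3S,4E)-2-methoxy-3-(triethylsilyloxy)hex-4-enal; 16 (P)-tributyl(penta-2,3-dien-2-yl)stannane
Product: 24 C20–C27 homopropargylic alcohol (22,23-syn and 23,24-syn)
Conditions: 16 (1.5 equiv), MgBr2·OEt2 (3 equiv), CH2Cl2, −23 °C
Reagents that add atoms: none
Why: Marshall allenylstannane addition (anti SE2'), where MgBr2 chelation of the aldehyde and α-methoxy oxygens gives the 23,24-syn relation and the acyclic transition state of the (P)-allene gives the 22,23-syn relation, a matched pairing.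

Step 17
Reactants: 24 C20–C27 homopropargylic alcohol
Product: 25 TBS ether of the homopropargylic alcohol
Conditions: TBSOTf, 2,6-lutidine, CH2Cl2, 0 °C
Reagents that add atoms: tert-butyldimethylsilyl triflate, CC(C)(C)[Si](C)(C)OS(=O)(=O)C(F)(F)F
Why: Routine silylation of the C23 hydroxyl.

Step 18
Reactants: 25 TBS ether of the homopropargylic alcohol
Product: 27 (E)-vinyl iodide C20–C27, via vinylstannane 26 (not isolated)
Conditions: Bu3SnH, PdCl2(PPh3)2 (5 mol %), THF, rt; then I2, CH2Cl2, 0 °C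
Reagents that add atoms: iodine, II
Why: Palladium-catalysed syn hydrostannation places tin on the less hindered methyl-bearing alkyne carbon, and iododestannylation with retention gives the (E)-trisubstituted vinyl iodide while the propenyl group is untouched.

Step 19
Reactants: 27 (E)-vinyl iodide C20–C27; 12 C27–C36 side-chain alkene
Product: 28 east fragment C20–C36 (vinyl iodide)
Conditions: 12 (2 equiv), second-generation Hoveyda–Grubbs catalyst RuCl2(H2IMes)(=CH-C6H4-2-OiPr) (10 mol %), CH2Cl2, 40 °C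
Reagents that add atoms: none
Why: Olefin cross-metathesis between the propenyl group and the unhindered terminal alkene releases propene and gives the (E)-C26=C27 alkene; the trisubstituted vinyl iodide does not take part.

## Middle fragment (C10–C19)

Step 20
Reactants: 29 ethanol
Product: 30 ethyl N,N-diisopropylcarbamate
Conditions: N,N-diisopropylcarbamoyl chloride, Et3N, CH2Cl2, reflux
Reagents that add atoms: N,N-diisopropylcarbamoyl chloride, CC(C)N(C(C)C)C(Cl)=O
Why: Carbamoylation gives the Hoppe carbamate needed for directed α-lithiation.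

Step 21
Reactants: 31 propyne
Product: 32 (Z)-1,2-bis(trimethylstannyl)propene
Conditions: Me3SnSnMe3, Pd(PPh3)4 (2 mol %), THF, 60 °C, sealed tube
Reagents that add atoms: hexamethylditin, C[Sn](C)(C)[Sn](C)(C)C
Why: Palladium-catalysed distannation of a terminal alkyne is a syn addition and gives the cis-distannylalkene.

Step 22
Reactants: 33 3-(trimethylsilyl)propynal; 2 allyl methyl ether
Product: 35 (3R,4R)-4-methoxy-1-(trimethylsilyl)hex-5-en-1-yn-3-ol, via methoxyallylborane 34 (not isolated)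
Conditions: 2, sBuLi, THF, −78 °C; (−)-Ipc2BOMe; BF3·OEt2; 33, −78 °C; then pH 7 buffer, H2O2, MeOH, 0 °C
Reagents that add atoms: none
Why: Brown (Z)-γ-methoxyallylboration, now with the (−)-Ipc reagent adding to the Si face of the ynal, gives the syn C16 methoxy/C17 hydroxy pair.

Step 23
Reactants: 35 (3R,4R)-4-methoxy-1-(trimethylsilyl)hex-5-en-1-yn-3-ol
Product: 36 (3R,4R)-3-(tert-butyldimethylsilyloxy)-4-methoxy-1-(trimethylsilyl)hex-5-en-1-yne
Conditions: TBSOTf, 2,6-lutidine, CH2Cl2, −78 °C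
Reagents that add atoms: tert-butyldimethylsilyl triflate, CC(C)(C)[Si](C)(C)OS(=O)(=O)C(F)(F)F
Why: Routine silylation of the C17 hydroxyl before the organoboron chemistry.

Step 24
Reactants: 36 (3R,4R)-3-(tert-butyldimethylsilyloxy)-4-methoxy-1-(trimethylsilyl)hex-5-en-1-yne
Product: 37 primary pinacol boronate C14–C19
Conditions: pinacolborane, [Ir(cod)Cl]2 (1.5 mol %), dppe (3 mol %), CH2Cl2, rt
Reagents that add atoms: pinacolborane, CC1(C)OBOC1(C)C
Why: Iridium-catalysed hydroboration of the terminal alkene is anti-Markovnikov and puts boron on C14, leaving the silylalkyne alone.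

Step 25
Reactants: 37 primary pinacol boronate C14–C19
Product: 39 homologated pinacol boronate C13–C19, via chloromethyl boronate complex 38 (not isolated)
Conditions: BrCH2Cl, nBuLi, THF, −78 °C → rt
Reagents that add atoms: bromochloromethane, ClCBr
Why: Matteson homologation, in which (chloromethyl)lithium adds to boron and C14 migrates from boron to carbon with loss of chloride (1,2-metallate shift), inserts C13.

Step 26
Reactants: 39 homologated pinacol boronate C13–C19; 30 ethyl N,N-diisopropylcarbamate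
Product: 42 secondary pinacol boronate C12–C19, via lithiated carbamate 40 (not isolated), via boronate complex 41 (not isolated)
Conditions: 30, sBuLi, (−)-sparteine, Et2O, −78 °C, 5 h; 39, −78 °C, 1 h; then 35 °C, 16 h
Reagents that add atoms: none
Why: Hoppe–Aggarwal lithiation–borylation, where (−)-sparteine gives the (S)-lithiated carbamate, borylation occurs with retention and the C13 chain migrates from boron to carbon with inversion (1,2-metallate shift), setting the C12 methyl stereocentre.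

Step 27
Reactants: 42 secondary pinacol boronate C12–C19; 32 (Z)-1,2-bis(trimethylstannyl)propene
Product: 45 middle fragment C10–C19 (C10 alkenylstannane, terminal C18–C19 alkyne), via stannylpropenyllithium 43 (not isolated), via alkenylboronate complex 44 (not isolated)
Conditions: 32, MeLi, THF, −78 °C; 42, −78 °C, 1 h; I2 (1.05 equiv), THF, −78 °C; NaOMe, MeOH, −78 °C → rt
Reagents that add atoms: none
Why: Proposed new method: a Zweifel olefination run with a β-stannyl alkenyllithium as a bimetallic linchpin, in which selective Sn–Li exchange at the terminal tin gives 43, this adds to the boronic ester to give 44, iodine attacks the electron-rich boron-bound alkene far faster than it cleaves a C–Sn bond at −78 °C, C12 migrates from boron to C11 with retention (1,2-metallate shift) anti to iodine, and methoxide-induced anti elimination of boron and iodine inverts the alkene geometry so that the (Z)-lithio reagent gives the (E)-alkenylstannane (methoxide also cleaves the alkynyl silane); the closest known reaction type is the Zweifel olefination of secondary boronic esters with substituted alkenyllithiums.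

## West fragment (C1–C9)

Step 28
Reactants: 46 allyl alcohol
Product: 47 allyl methoxymethyl ether
Conditions: MOMCl, iPr2NEt, CH2Cl2, 0 °C → rt
Reagents that add atoms: chloromethyl methyl ether, COCCl
Why: Standard acetal protection gives the ether needed for the alkoxyallylborane.

Step 29
Reactants: 33 3-(trimethylsilyl)propynal; 47 allyl methoxymethyl ether
Product: 49 (3R,4R)-4-(methoxymethoxy)-1-(trimethylsilyl)hex-5-en-1-yn-3-ol, via alkoxyallylborane 48 (not isolated)
Conditions: 47, sBuLi, THF, −78 °C; (−)-Ipc2BOMe; BF3·OEt2; 33, −78 °C; then pH 7 buffer, H2O2, MeOH, 0 °C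
Reagents that add atoms: none
Why: Brown (Z)-γ-(methoxymethoxy)allylboration with the (−)-Ipc reagent gives the syn C6/C7 diol pattern in the same absolute sense as step 22.

Step 30
Reactants: 49 (3R,4R)-4-(methoxymethoxy)-1-(trimethylsilyl)hex-5-en-1-yn-3-ol
Product: 50 (3R,4R)-1-(trimethylsilyl)hex-5-en-1-yne-3,4-diol
Conditions: HCl (cat.), MeOH, 40 °C
Reagents that add atoms: none
Why: Acid-catalysed acetal exchange removes the methoxymethyl group at a stage where nothing acid-sensitive is present.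

Step 31
Reactants: 50 (3R,4R)-1-(trimethylsilyl)hex-5-en-1-yne-3,4-diol
Product: 51 bis-TBS ether of the diol
Conditions: TBSOTf (2.5 equiv), 2,6-lutidine, CH2Cl2, 0 °C → rt
Reagents that add atoms: tert-butyldimethylsilyl triflate, CC(C)(C)[Si](C)(C)OS(=O)(=O)C(F)(F)F
Why: Both secondary hydroxyls are silylated so that all hydroxyl protection is fluoride-labile at the end.

Step 32
Reactants: 51 bis-TBS ether of the diol
Product: 52 terminal alkyne C4–C9
Conditions: K2CO3, MeOH, rt
Reagents that add atoms: none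
Why: Methanolysis cleaves the alkynyl C–Si bond selectively over the silyl ethers.

Step 33
Reactants: 52 terminal alkyne C4–C9
Product: 54 (E)-vinyl iodide C4–C9, via vinylstannane 53 (not isolated)
Conditions: Bu3SnH, PdCl2(PPh3)2 (5 mol %), THF, 0 °C; then I2, CH2Cl2, 0 °C
Reagents that add atoms: iodine, II
Why: Palladium-catalysed syn hydrostannation of the terminal alkyne next to a bulky silyloxy carbon gives the (E)-β-stannane, and iododestannylation with retention gives the (E)-iodide without touching the terminal alkene.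

Step 34
Reactants: 54 (E)-vinyl iodide C4–C9; 55 sorbic acid
Product: 56 west fragment C1–C9 [(2E,4E)-dienoic acid]
Conditions: 55 (3 equiv), second-generation Hoveyda–Grubbs catalyst RuCl2(H2IMes)(=CH-C6H4-2-OiPr) (10 mol %), CH2Cl2, 40 °C
Reagents that add atoms: none
Why: Olefin cross-metathesis occurs at the γ,δ-alkene of sorbic acid, since the α,β-alkene is electronically deactivated, and transfers the whole (2E,4E)-dienoic acid unit with loss of propene.

## Fragment union and endgame

Step 35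
Reactants: 45 middle fragment C10–C19; 28 east fragment C20–C36
Product: 59 C10–C36 alkenylstannane (C25 TES ether), via alkenylzirconocene 57 (not isolated), via alkenylzinc chloride 58 (not isolated)
Conditions: 45, Cp2Zr(H)Cl, THF, rt; ZnCl2, 0 °C; 28, Pd(PPh3)4 (5 mol %), THF, 0 °C → rt
Reagents that add atoms: none
Why: Syn hydrozirconation of the terminal alkyne, transmetallation to zinc and Negishi coupling with the vinyl iodide form the C19–C20 bond with retention at both alkenes; the alkenylstannane does not couple in the absence of copper.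

Step 36
Reactants: 59 C10–C36 alkenylstannane (C25 TES ether)
Product: 60 C10–C36 alkenylstannane with free C25 hydroxyl
Conditions: PPTS, MeOH/CH2Cl2, 0 °C
Reagents that add atoms: none
Why: Mild acidic methanolysis removes the secondary TES ether selectively in the presence of secondary TBS ethers.

Step 37
Reactants: 60 C10–C36 alkenylstannane with free C25 hydroxyl; 56 west fragment C1–C9
Product: 62 seco ester (C25 dienoate carrying C9 iodide and C10 stannane), via mixed anhydride 61 (not isolated)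
Conditions: 56, 2,4,6-trichlorobenzoyl chloride, Et3N, toluene, rt; then 60, DMAP, rt
Reagents that add atoms: none
Why: Yamaguchi esterification acylates the only free hydroxyl (C25) through the mixed anhydride without isomerising the dienoate.

Step 38
Reactants: 62 seco ester
Product: 63 hexakis-TBS macrolactone
Conditions: Pd2(dba)3 (10 mol %), AsPh3 (40 mol %), CuI (20 mol %), DMF, 1 mM, rt
Reagents that add atoms: none
Why: Intramolecular Stille coupling at high dilution forms the C9–C10 bond and the 26-membered ring with retention of both alkene geometries.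

Step 39
Reactants: 63 hexakis-TBS macrolactone
Product: 64 target macrolide CNP0328768.3
Conditions: HF·pyridine, pyridine, THF, 0 °C → rt
Reagents that add atoms: none
Why: Buffered fluoride-mediated desilylation removes all six TBS ethers while sparing the epoxide, the allylic alcohols and the dienoate.

## Compound list

1 | butanal | CCCC=O | starting material
2 | allyl methyl ether | C=CCOC | starting material
3 | [(Z)-3-methoxyallyl]bis[(+)-isopinocampheyl]borane | CO/C=C\CB([C@H]1C[C@H]2C[C@@H]([C@@H]1C)C2(C)C)[C@H]1C[C@H]2C[C@@H]([C@@H]1C)C2(C)C | intermediate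
4 | (3S,4S)-3-methoxyhept-1-en-4-ol | CCC[C@H](O)[C@@H](OC)C=C | intermediate
5 | (3S,4S)-4-(tert-butyldimethylsilyloxy)-3-methoxyhept-1-ene | CCC[C@H](O[Si](C)(C)C(C)(C)C)[C@@H](OC)C=C | intermediate
6 | methacrolein | CC(=C)C=O | starting material
7 | (2E,4S,5S)-5-(tert-butyldimethylsilyloxy)-4-methoxy-2-methyloct-2-enal | CCC[C@H](O[Si](C)(C)C(C)(C)C)[C@@H](OC)/C=C(\C)C=O | intermediate
8 | (2E,4S,5S)-5-(tert-butyldimethylsilyloxy)-4-methoxy-2-methyloct-2-en-1-ol | CCC[C@H](O[Si](C)(C)C(C)(C)C)[C@@H](OC)/C=C(\C)CO | intermediate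
9 | C29–C36 epoxy alcohol (C33 TBS ether, configured as in the target) | CCC[C@H](O[Si](C)(C)C(C)(C)C)[C@@H](OC)[C@H]1O[C@]1(C)CO | intermediate
10 | C29–C36 epoxy aldehyde | CCC[C@H](O[Si](C)(C)C(C)(C)C)[C@@H](OC)[C@H]1O[C@]1(C)C=O | intermediate
11 | C27–C36 homoallylic alcohol (free C29–OH) | CCC[C@H](O[Si](C)(C)C(C)(C)C)[C@@H](OC)[C@H]1O[C@]1(C)[C@@H](O)CC=C | intermediate
12 | C27–C36 side-chain alkene (C29, C33 bis-TBS ether) | CCC[C@H](O[Si](C)(C)C(C)(C)C)[C@@H](OC)[C@H]1O[C@]1(C)[C@@H](O[Si](C)(C)C(C)(C)C)CC=C | intermediate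
13 | pent-3-yn-2-one | CC#CC(C)=O | starting material
14 | (R)-pent-3-yn-2-ol | C[C@@H](O)C#CC | intermediate
15 | (R)-pent-3-yn-2-yl methanesulfonate | C[C@@H](OS(C)(=O)=O)C#CC | intermediate
16 | (P)-tributyl(penta-2,3-dien-2-yl)stannane | CC=[C@@]=C(C)[Sn](CCCC)(CCCC)CCCC | intermediate
17 | methoxyacetyl chloride | COCC(Cl)=O | starting material
18 | (R)-4-benzyl-3-(methoxyacetyl)-1,3-oxazolidine-2-thione | COCC(=O)N1[C@H](Cc2ccccc2)COC1=S | intermediate
19 | (E)-crotonaldehyde | C/C=C/C=O | starting material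
20 | trichlorotitanium (Z)-enolate of 18 | CO/C=C(\O[Ti](Cl)(Cl)Cl)N1[C@H](Cc2ccccc2)COC1=S | intermediate
21 | (R)-4-benzyl-3-[(2S,3S,4E)-3-hydroxy-2-methoxyhex-4-enoyl]-1,3-oxazolidine-2-thione | C/C=C/[C@H](O)[C@H](OC)C(=O)N1[C@H](Cc2ccccc2)COC1=S | intermediate
22 | TES ether of 21 | C/C=C/[C@H](O[Si](CC)(CC)CC)[C@H](OC)C(=O)N1[C@H](Cc2ccccc2)COC1=S | intermediate
23 | (2S,3S,4E)-2-methoxy-3-(triethylsilyloxy)hex-4-enal | C/C=C/[C@H](O[Si](CC)(CC)CC)[C@H](OC)C=O | intermediate
24 | C20–C27 homopropargylic alcohol (C25 TES ether, free C23–OH) | C/C=C/[C@H](O[Si](CC)(CC)CC)[C@H](OC)[C@@H](O)[C@H](C)C#CC | intermediate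
25 | C20–C27 alkyne (C23 TBS, C25 TES) | C/C=C/[C@H](O[Si](CC)(CC)CC)[C@H](OC)[C@@H](O[Si](C)(C)C(C)(C)C)[C@H](C)C#CC | intermediate
26 | C20 tributylstannyl alkene from 25 | C/C=C/[C@H](O[Si](CC)(CC)CC)[C@H](OC)[C@@H](O[Si](C)(C)C(C)(C)C)[C@H](C)/C=C(C)/[Sn](CCCC)(CCCC)CCCC | intermediate
27 | C20–C27 (E)-vinyl iodide | C/C=C/[C@H](O[Si](CC)(CC)CC)[C@H](OC)[C@@H](O[Si](C)(C)C(C)(C)C)[C@H](C)/C=C(C)/I | intermediate
28 | east fragment C20–C36 (C20 iodide; C23, C29, C33 TBS; C25 TES) | CCC[C@H](O[Si](C)(C)C(C)(C)C)[C@@H](OC)[C@H]1O[C@]1(C)[C@@H](O[Si](C)(C)C(C)(C)C)C/C=C/[C@H](O[Si](CC)(CC)CC)[C@H](OC)[C@@H](O[Si](C)(C)C(C)(C)C)[C@H](C)/C=C(C)/I | intermediate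
29 | ethanol | CCO | starting material
30 | ethyl N,N-diisopropylcarbamate | CCOC(=O)N(C(C)C)C(C)C | intermediate
31 | propyne | CC#C | starting material
32 | (Z)-1,2-bis(trimethylstannyl)propene | C[Sn](C)(C)/C=C(/C)[Sn](C)(C)C | intermediate
33 | 3-(trimethylsilyl)propynal | C[Si](C)(C)C#CC=O | starting material
34 | [(Z)-3-methoxyallyl]bis[(−)-isopinocampheyl]borane | CO/C=C\CB([C@@H]1C[C@@H]2C[C@H]([C@H]1C)C2(C)C)[C@@H]1C[C@@H]2C[C@H]([C@H]1C)C2(C)C | intermediate
35 | (3R,4R)-4-methoxy-1-(trimethylsilyl)hex-5-en-1-yn-3-ol | C=C[C@@H](OC)[C@H](O)C#C[Si](C)(C)C | intermediate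
36 | (3R,4R)-3-(tert-butyldimethylsilyloxy)-4-methoxy-1-(trimethylsilyl)hex-5-en-1-yne | C=C[C@@H](OC)[C@H](O[Si](C)(C)C(C)(C)C)C#C[Si](C)(C)C | intermediate
37 | primary pinacol boronate C14–C19 (boron on C14) | CC1(C)OB(CC[C@@H](OC)[C@H](O[Si](C)(C)C(C)(C)C)C#C[Si](C)(C)C)OC1(C)C | intermediate
38 | lithium (chloromethyl)boronate complex of 37 | [Li+].CC1(C)O[B-](CCl)(CC[C@@H](OC)[C@H](O[Si](C)(C)C(C)(C)C)C#C[Si](C)(C)C)OC1(C)C | intermediate
39 | homologated pinacol boronate C13–C19 (boron on C13) | CC1(C)OB(CCC[C@@H](OC)[C@H](O[Si](C)(C)C(C)(C)C)C#C[Si](C)(C)C)OC1(C)C | intermediate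
40 | (S)-1-lithioethyl N,N-diisopropylcarbamate (sparteine complex) | C[C@H]([Li])OC(=O)N(C(C)C)C(C)C | intermediate
41 | lithium boronate complex of 39 with 40 | [Li+].C[C@@H](OC(=O)N(C(C)C)C(C)C)[B-]1(CCC[C@@H](OC)[C@H](O[Si](C)(C)C(C)(C)C)C#C[Si](C)(C)C)OC(C)(C)C(C)(C)O1 | intermediate
42 | secondary pinacol boronate C12–C19 (boron on C12, C12 configured as in the target) | CC1(C)OB([C@H](C)CCC[C@@H](OC)[C@H](O[Si](C)(C)C(C)(C)C)C#C[Si](C)(C)C)OC1(C)C | intermediate
43 | (Z)-1-lithio-2-(trimethylstannyl)propene | [Li]/C=C(/C)[Sn](C)(C)C | intermediate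
44 | lithium alkenylboronate complex of 42 with 43 | [Li+].CC1(C)O[B-](/C=C(/C)[Sn](C)(C)C)([C@H](C)CCC[C@@H](OC)[C@H](O[Si](C)(C)C(C)(C)C)C#C[Si](C)(C)C)OC1(C)C | intermediate
45 | middle fragment C10–C19 [(E)-C10 trimethylstannyl alkene, terminal alkyne, C17 TBS] | C[Sn](C)(C)/C(C)=C/[C@H](C)CCC[C@@H](OC)[C@H](O[Si](C)(C)C(C)(C)C)C#C | intermediate
46 | allyl alcohol | C=CCO | starting material
47 | allyl methoxymethyl ether | C=CCOCOC | intermediate
48 | [(Z)-3-(methoxymethoxy)allyl]bis[(−)-isopinocampheyl]borane | COCO/C=C\CB([C@@H]1C[C@@H]2C[C@H]([C@H]1C)C2(C)C)[C@@H]1C[C@@H]2C[C@H]([C@H]1C)C2(C)C | intermediate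
49 | (3R,4R)-4-(methoxymethoxy)-1-(trimethylsilyl)hex-5-en-1-yn-3-ol | C=C[C@@H](OCOC)[C@H](O)C#C[Si](C)(C)C | intermediate
50 | (3R,4R)-1-(trimethylsilyl)hex-5-en-1-yne-3,4-diol | C=C[C@@H](O)[C@H](O)C#C[Si](C)(C)C | intermediate
51 | bis-TBS ether of 50 | C=C[C@@H](O[Si](C)(C)C(C)(C)C)[C@H](O[Si](C)(C)C(C)(C)C)C#C[Si](C)(C)C | intermediate
52 | terminal alkyne C4–C9 (C6, C7 bis-TBS) | C=C[C@@H](O[Si](C)(C)C(C)(C)C)[C@H](O[Si](C)(C)C(C)(C)C)C#C | intermediate
53 | (E)-C9 tributylstannyl alkene from 52 | C=C[C@@H](O[Si](C)(C)C(C)(C)C)[C@H](O[Si](C)(C)C(C)(C)C)/C=C/[Sn](CCCC)(CCCC)CCCC | intermediate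
54 | (E)-vinyl iodide C4–C9 | C=C[C@@H](O[Si](C)(C)C(C)(C)C)[C@H](O[Si](C)(C)C(C)(C)C)/C=C/I | intermediate
55 | sorbic acid | C/C=C/C=C/C(=O)O | starting material
56 | west fragment C1–C9 [(2E,4E,8E)-dienoic acid, C9 iodide, C6, C7 bis-TBS] | OC(=O)/C=C/C=C/[C@@H](O[Si](C)(C)C(C)(C)C)[C@H](O[Si](C)(C)C(C)(C)C)/C=C/I | intermediate
57 | C19 alkenylzirconocene chloride from 45 | C[Sn](C)(C)/C(C)=C/[C@H](C)CCC[C@@H](OC)[C@H](O[Si](C)(C)C(C)(C)C)/C=C/[Zr](Cl)(C1C=CC=C1)C1C=CC=C1 | intermediate
58 | C19 alkenylzinc chloride from 57 | C[Sn](C)(C)/C(C)=C/[C@H](C)CCC[C@@H](OC)[C@H](O[Si](C)(C)C(C)(C)C)/C=C/[Zn]Cl | intermediate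
59 | C10–C36 alkenylstannane (C25 TES; C17, C23, C29, C33 TBS) | CCC[C@H](O[Si](C)(C)C(C)(C)C)[C@@H](OC)[C@H]1O[C@]1(C)[C@@H](O[Si](C)(C)C(C)(C)C)C/C=C/[C@H](O[Si](CC)(CC)CC)[C@H](OC)[C@@H](O[Si](C)(C)C(C)(C)C)[C@H](C)/C=C(C)/C=C/[C@@H](O[Si](C)(C)C(C)(C)C)[C@H](OC)CCC[C@@H](C)/C=C(C)/[Sn](C)(C)C | intermediate
60 | C10–C36 alkenylstannane with free C25–OH | CCC[C@H](O[Si](C)(C)C(C)(C)C)[C@@H](OC)[C@H]1O[C@]1(C)[C@@H](O[Si](C)(C)C(C)(C)C)C/C=C/[C@H](O)[C@H](OC)[C@@H](O[Si](C)(C)C(C)(C)C)[C@H](C)/C=C(C)/C=C/[C@@H](O[Si](C)(C)C(C)(C)C)[C@H](OC)CCC[C@@H](C)/C=C(C)/[Sn](C)(C)C | intermediate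
61 | mixed 2,4,6-trichlorobenzoic anhydride of 56 | O=C(OC(=O)c1c(Cl)cc(Cl)cc1Cl)/C=C/C=C/[C@@H](O[Si](C)(C)C(C)(C)C)[C@H](O[Si](C)(C)C(C)(C)C)/C=C/I | intermediate
62 | seco ester (C25 dienoate; C9 iodide, C10 stannane) | CCC[C@H](O[Si](C)(C)C(C)(C)C)[C@@H](OC)[C@H]1O[C@]1(C)[C@@H](O[Si](C)(C)C(C)(C)C)C/C=C/[C@H](OC(=O)/C=C/C=C/[C@@H](O[Si](C)(C)C(C)(C)C)[C@H](O[Si](C)(C)C(C)(C)C)/C=C/I)[C@H](OC)[C@@H](O[Si](C)(C)C(C)(C)C)[C@H](C)/C=C(C)/C=C/[C@@H](O[Si](C)(C)C(C)(C)C)[C@H](OC)CCC[C@@H](C)/C=C(C)/[Sn](C)(C)C | intermediate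
63 | hexakis-TBS macrolactone (C6, C7, C17, C23, C29, C33 TBS ethers of the target) | CCC[C@H](O[Si](C)(C)C(C)(C)C)[C@@H](OC)[C@H]1O[C@]1(C)[C@@H](O[Si](C)(C)C(C)(C)C)C/C=C/[C@@H]1OC(=O)/C=C/C=C/[C@@H](O[Si](C)(C)C(C)(C)C)[C@H](O[Si](C)(C)C(C)(C)C)/C=C/C(C)=C/[C@H](C)CCC[C@@H](OC)[C@H](O[Si](C)(C)C(C)(C)C)/C=C/C(C)=C/[C@@H](C)[C@H](O[Si](C)(C)C(C)(C)C)[C@H]1OC | intermediate
64 | target macrolide CNP0328768.3 | CCC[C@H](O)[C@@H](OC)[C@H]1O[C@]1(C)[C@@H](O)C/C=C/[C@@H]1OC(=O)/C=C/C=C/[C@@H](O)[C@H](O)/C=C/C(C)=C/[C@H](C)CCC[C@@H](OC)[C@H](O)/C=C/C(C)=C/[C@@H](C)[C@H](O)[C@H]1OC | target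

## Step count and risks

Total step count: 39. Longest linear sequence: 14 steps (steps 1–8, 19, 35–39).

Three steps most likely to fail:

Step 27 (the proposed stannyl-linchpin Zweifel olefination; iodine may attack the C–Sn bond or the crowded iodination/elimination may stall). The fallback uses known chemistry only and sets out from 42. Zweifel-type coupling of 42 with α-lithiated vinyl N,N-diisopropylcarbamate (LiN(iPr)2, THF, −78 °C; then I2, MeOH) gives the 1-alkylvinyl carbamate F1. Elimination with LiN(iPr)2 (THF, −78 °C → rt) gives the terminal alkyne F2 with C12 retained. Deprotonation with nBuLi and quench with MeI gives the methyl alkyne F3. Palladium-catalysed hydrostannation (Me3SnH, PdCl2(PPh3)2, THF), with tin going to the methyl-bearing carbon, gives the silylalkynyl alkenylstannane F4. K2CO3 in MeOH then removes the alkynyl silyl group and the route is rejoined at 45.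

Step 34 (cross-metathesis with sorbic acid; a hindered allylic bis-silyl ether, a conjugated diene partner and a free acid together may give low conversion or truncated products). The fallback sets out from 54 and builds the dienoic acid stepwise. Cross-metathesis of 54 with crotonaldehyde 19 (same ruthenium catalyst) gives the enal F5. Wittig reaction with Ph3P=CHCO2Me (CH2Cl2, rt) gives the methyl dienoate F6. Hydrolysis with Me3SnOH (ClCH2CH2Cl, 80 °C) returns the route at 56.

Step 38 (Stille macrocyclisation at a hindered α-methyl alkenylstannane; oligomerisation or protodestannylation may compete). The fallback moves the ring closure to the lactone bond and sets out from 59. Intermolecular Stille coupling of 59 with 56 (Pd2(dba)3, AsPh3, CuI, DMF, rt) gives the seco acid TES ether F7. PPTS in MeOH/CH2Cl2 at 0 °C frees the C25 hydroxyl to give the seco hydroxy acid F8. Yamaguchi macrolactonisation (2,4,6-trichlorobenzoyl chloride, Et3N, THF; then DMAP, toluene, high dilution) closes the 26-membered ring and rejoins the route at 63.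

## Further compounds

F1 | step 27 | 1-alkylvinyl N,N-diisopropylcarbamate C11–C19 | C=C(OC(=O)N(C(C)C)C(C)C)[C@H](C)CCC[C@@H](OC)[C@H](O[Si](C)(C)C(C)(C)C)C#C[Si](C)(C)C
F2 | step 27 | terminal alkyne C11–C19 (C19 silylalkyne retained) | C#C[C@H](C)CCC[C@@H](OC)[C@H](O[Si](C)(C)C(C)(C)C)C#C[Si](C)(C)C
F3 | step 27 | methyl alkyne C10–C19 | CC#C[C@H](C)CCC[C@@H](OC)[C@H](O[Si](C)(C)C(C)(C)C)C#C[Si](C)(C)C
F4 | step 27 | (E)-C10 trimethylstannyl alkene with C19 silylalkyne | C[Sn](C)(C)/C(C)=C/[C@H](C)CCC[C@@H](OC)[C@H](O[Si](C)(C)C(C)(C)C)C#C[Si](C)(C)C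
F5 | step 34 | (2E,6E)-enal C3–C9 (C6, C7 bis-TBS, C9 iodide) | O=C/C=C/[C@@H](O[Si](C)(C)C(C)(C)C)[C@H](O[Si](C)(C)C(C)(C)C)/C=C/I
F6 | step 34 | methyl (2E,4E,8E)-dienoate C1–C9 | COC(=O)/C=C/C=C/[C@@H](O[Si](C)(C)C(C)(C)C)[C@H](O[Si](C)(C)C(C)(C)C)/C=C/I
F7 | step 38 | seco acid C1–C36 (C25 TES ether, six TBS ethers) | CCC[C@H](O[Si](C)(C)C(C)(C)C)[C@@H](OC)[C@H]1O[C@]1(C)[C@@H](O[Si](C)(C)C(C)(C)C)C/C=C/[C@H](O[Si](CC)(CC)CC)[C@H](OC)[C@@H](O[Si](C)(C)C(C)(C)C)[C@H](C)/C=C(C)/C=C/[C@@H](O[Si](C)(C)C(C)(C)C)[C@H](OC)CCC[C@@H](C)/C=C(C)/C=C/[C@@H](O[Si](C)(C)C(C)(C)C)[C@H](O[Si](C)(C)C(C)(C)C)/C=C/C=C/C(=O)O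
F8 | step 38 | seco hydroxy acid C1–C36 (free C25–OH, six TBS ethers) | CCC[C@H](O[Si](C)(C)C(C)(C)C)[C@@H](OC)[C@H]1O[C@]1(C)[C@@H](O[Si](C)(C)C(C)(C)C)C/C=C/[C@H](O)[C@H](OC)[C@@H](O[Si](C)(C)C(C)(C)C)[C@H](C)/C=C(C)/C=C/[C@@H](O[Si](C)(C)C(C)(C)C)[C@H](OC)CCC[C@@H](C)/C=C(C)/C=C/[C@@H](O[Si](C)(C)C(C)(C)C)[C@H](O[Si](C)(C)C(C)(C)C)/C=C/C=C/C(=O)O
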